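**Plan**
1. Cuts: the two C15–O ester bonds (acyl carbon on C2' of isocitrate units 2 and 3) give three copies of one drimane–isocitrate monomer; then its C11–O–C1' ether (allylic bromide + hydroxy triester) and the isocitrate C2'–C3' bond (alkylation of D-malate).
2. Ring A is cut by a retro ring contraction. C4 carries a methyl and the oxidised carbon C15 next to the ring-fusion CH C5, which is the 1-methylcycloalkane-1-carbaldehyde pattern left by contraction of a 1-methylcycloalkene oxide. C15 is therefore first a ring atom between C4 and C5 of a seven-membered ring C10–C1–C2–C3–C4–C15–C5.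
3. Forward: ring B (2-methylcyclohexenone) → conjugate vinylation/alkylation → seven-membered ring by ring-closing metathesis → α-epoxide → contraction to ring A (C15 leaves the ring as CHO) → C9 ketone converted to the C11 allylic bromide → ether → reductive allylic transposition to the C8=C12 methylene.
4. Assembly: monomer acid + monomer alcohol → dimer; desilylation; second monomer acid → trimer; three deprotections.
5. Stereochemistry: C5 from the chiral copper catalyst, C10 from alkylation anti to vinyl, C4 from the epoxide face and the anti 1,2-shift, C9 from α-face hydrogen delivery; C1' from D-malic acid, C2' from anti alkylation.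

Key step: step 8

Assumption: drimane locants are used (C11 on C9, C12 on C8, C15 = the oxygen-bearing carbon on C4, methyls on C4β and C10β; isocitrate chain C1' = ether carbon, C2', C3' = CH2); the C8 configuration of 21 and 23 is left open because step 15 erases it.

Step 1
Reactants: 1 (R)-malic acid
Product: 3 (R)-malic acid 1-methyl ester, via trifluoroacetylated malic anhydride 2 (not isolated)
Conditions: (CF3CO)2O, neat, 0 °C → rt; concentrate; MeOH, 0 °C → rt
Reagents that add atoms: methanol (CO)
Why: Cyclic anhydride formation and regioselective alcoholysis at the more electrophilic carbonyl next to the acyloxy carbon should give the 1-monoester with the stereocentre untouched.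

Step 2
Reactants: 3 (R)-malic acid 1-methyl ester
Product: 4 4-allyl 1-methyl (R)-malate
Conditions: Cs2CO3 (0.5 equiv), allyl bromide, DMF, 0 °C → rt
Reagents that add atoms: allyl bromide (C=CCBr)
Why: SN2 O-alkylation of the caesium carboxylate differentiates the two carboxyl groups without touching the carbinol centre.

Step 3
Reactants: 4 4-allyl 1-methyl (R)-malate; 5 tert-butyl bromoacetate
Product: 7 hydroxy triester 3-tert-butyl 1-methyl 2-allyl (1R,2S)-1-hydroxypropane-1,2,3-tricarboxylate, via dilithium alkoxide enolate 6 (not isolated)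
Conditions: LiN(SiMe3)2 (2.1 equiv), THF, −78 °C; then 5, −78 → −50 °C; AcOH, −78 °C
Reagents that add atoms: none
Why: Fráter–Seebach alkylation: the chelated alkoxide–enolate is alkylated anti to the C1'–O bond, which should set C2' as S (natural isocitrate configuration), while the bulky tert-butyl ester keeps the alkoxide from lactonising.

Step 4
Reactants: 8 2-methylcyclohex-2-en-1-one; 9 vinylmagnesium bromide
Product: 11 (S)-trimethyl[(2-methyl-3-vinylcyclohex-1-en-1-yl)oxy]silane, via bromomagnesium enolate 10 (not isolated)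
Conditions: Cu(OTf)2 (3 mol %), chiral imidazolinium salt (N-heterocyclic carbene precursor, 4 mol %), Et2O, −30 °C; then Me3SiCl, Et3N, −30 → 0 °C
Reagents that add atoms: chlorotrimethylsilane (C[Si](C)(C)Cl)
Why: Copper-catalysed asymmetric conjugate addition of a Grignard reagent to an α-methyl cyclic enone with silyl trapping; the chiral carbene–copper complex (enantiomer chosen for the S adduct) selects the enone face and sets C5.

Step 5
Reactants: 11 silyl enol ether; 12 5-bromo-2-methylpent-1-ene
Product: 14 (2S,3S)-2-methyl-2-(4-methylpent-4-en-1-yl)-3-vinylcyclohexan-1-one, via lithium enolate 13 (not isolated)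
Conditions: MeLi, THF, 0 °C; then 12, HMPA, −40 °C → rt
Reagents that add atoms: none
Why: Regiospecific lithium enolate generation from the silyl enol ether and SN2 alkylation; the bromide should approach anti to the neighbouring vinyl group and so set the quaternary C10 (chain trans to vinyl, methyl cis).

Step 6
Reactants: 14 dienyl ketone
Product: 15 (4aS,9aS)-6,9a-dimethyl-2,3,4,4a,7,8,9,9a-octahydro-1H-benzo[7]annulen-1-one
Conditions: second-generation Grubbs catalyst (H2IMes)(PCy3)Cl2Ru=CHPh (5 mol %), CH2Cl2 (0.005 M), 40 °C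
Reagents that add atoms: none
Why: Ring-closing metathesis of the vinyl and isopropenyl groups should form the trans-fused cycloheptene with its trisubstituted C4=C15 alkene; no stereocentre changes.

Step 7
Reactants: 15 bicyclic alkene
Product: 16 α-epoxide of 15 (oxirane across C4–C15; oxygen anti to the angular methyl)
Conditions: mCPBA, NaHCO3, CH2Cl2, 0 °C
Reagents that add atoms: mCPBA (OOC(=O)c1cccc(Cl)c1)
Why: Prilezhaev epoxidation of the only electron-rich alkene; in the trans-fused chair cycloheptene ring B and the angular methyl lie on one face, so the peracid should attack the open face syn to the pseudo-axial C5–H and set C4 and C15 as the α-epoxide.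

Step 8
Reactants: 16 α-epoxide
Product: 17 9-oxo-11,12-dinordriman-15-al [(1R,4aS,8aS)-1,4a-dimethyl-5-oxodecahydronaphthalene-1-carbaldehyde]
Conditions: MeAl(OC6H2-2,6-tBu2-4-Br)2 (MABR, 2.2 equiv), CH2Cl2, −78 → −20 °C
Reagents that add atoms: none
Why: The aluminium Lewis acid binds the epoxide oxygen and the tertiary C4–O bond ionises; C5 then shifts from C15 to C4 on the face opposite the departing oxygen, so the seven-membered ring (C10, C1, C2, C3, C4, C15, C5) contracts to six-membered ring A and C15 leaves the ring as the aluminium-bound formyl group. The closest known reaction type is the Meinwald (semipinacol) rearrangement of 1-methylcycloalkene oxides to 1-methylcycloalkane-1-carbaldehydes with bulky aluminium phenoxides. Ring A is not closed by a cyclisation; it arises by this suprafacial 1,2-alkyl shift inside the existing ring. The new quaternary C4 is fixed by the epoxide configuration because migration is anti to the C4–O bond (α-oxygen gives 4β-methyl and 4α-formyl), and C5 migrates with retention so the trans ring fusion is kept. The step needs C4–O rather than C15–O cleavage, which the tertiary carbon secures, and alkyl rather than hydride shift from C15, for which the bulky Lewis acid (it favours the less hindered aldehyde complex) and the strain-free cyclohexane are relied on.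

Step 9
Reactants: 17 keto aldehyde
Product: 18 15-hydroxy-11,12-dinordriman-9-one [(4aS,5R,8aS)-5-(hydroxymethyl)-5,8a-dimethyloctahydronaphthalen-1(2H)-one]
Conditions: NaBH4 (0.3 equiv), EtOH–CH2Cl2, −78 °C
Reagents that add atoms: none
Why: Chemoselective borohydride reduction of the aldehyde beside the hindered ketone (flanked by quaternary C10) at low temperature; no new stereocentre.

Step 10
Reactants: 18 hydroxy ketone
Product: 19 15-(tert-butyldiphenylsilyloxy)-11,12-dinordriman-9-one
Conditions: TBDPSCl, imidazole, DMF, rt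
Reagents that add atoms: tert-butylchlorodiphenylsilane (CC(C)(C)[Si](Cl)(c1ccccc1)c1ccccc1)
Why: Standard silylation of the primary neopentyl alcohol protects C15–OH through the ring B chemistry.

Step 11
Reactants: 19 silyloxy ketone
Product: 20 15-(tert-butyldiphenylsilyloxy)-12-nordrim-9(11)-ene
Conditions: Ph3PCH3Br, KOtBu, toluene, 90 °C
Reagents that add atoms: methyltriphenylphosphonium bromide (C[P+](c1ccccc1)(c1ccccc1)c1ccccc1.[Br-])
Why: Wittig methylenation of the hindered ketone under salt-free forcing conditions installs C11 as an exocyclic methylene.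

Step 12
Reactants: 20 exocyclic alkene
Product: 21 15-(tert-butyldiphenylsilyloxy)-12-nordrim-9(11)-en-8-ol (both C8 epimers)
Conditions: SeO2 (0.5 equiv), t-BuOOH, CH2Cl2, rt
Reagents that add atoms: selenium dioxide (O=[Se]=O), tert-butyl hydroperoxide (CC(C)(C)OO)
Why: Selenium dioxide allylic oxidation (ene reaction, then [2,3]-sigmatropic shift) can only occur at C8 because C10 is quaternary; the C8 configuration is of no consequence.

Step 13
Reactants: 21 allylic alcohol
Product: 22 15-(tert-butyldiphenylsilyloxy)-12-nordrim-9(11)-en-8-one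
Conditions: Dess–Martin periodinane, NaHCO3, CH2Cl2, 0 °C → rt
Reagents that add atoms: none
Why: Dess–Martin oxidation gives the α-methylene ketone under neutral conditions.

Step 14
Reactants: 22 α-methylene ketone
Product: 23 8,12-epoxy-15-(tert-butyldiphenylsilyloxy)drim-9(11)-ene (spiro-oxirane at C8)
Conditions: Me3SI, n-BuLi, THF, −10 → 0 °C
Reagents that add atoms: trimethylsulfonium iodide (C[S+](C)C.[I-])
Why: Corey–Chaykovsky epoxidation: the sulfonium ylide adds 1,2 to the enone carbonyl and closes the oxirane (3-exo-tet), bringing in C12; the C8 configuration is erased in the next step.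

Step 15
Reactants: 23 vinyl oxirane
Product: 24 11-bromo-15-(tert-butyldiphenylsilyloxy)-12-(trimethylsilyloxy)drim-8-ene
Conditions: Me3SiBr, CH2Cl2, −78 °C
Reagents that add atoms: bromotrimethylsilane (C[Si](C)(C)Br)
Why: Silyl-assisted 1,4-opening (SN2') of the 2-alkenyl oxirane: the tertiary allylic C8–O bond ionises and bromide attacks the primary terminus C11, which should give the primary allylic bromide with the tetrasubstituted C8=C9 alkene and the silylated C12 oxygen.

Step 16
Reactants: 24 allylic bromide; 7 hydroxy triester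
Product: 26 C11–O–C1' ether with free C12 hydroxyl, via C12 trimethylsilyl ether 25 (not isolated)
Conditions: Ag2O, 4 Å molecular sieves, CH2Cl2, dark, rt; then PPTS (cat.), MeOH, 0 °C
Reagents that add atoms: none
Why: Ag2O-promoted Williamson etherification of the α-hydroxy ester by the primary allylic bromide runs without strong base, so C1' and C2' should keep their configuration and neither β-elimination nor lactonisation is provoked; the brief acidic methanolysis only frees the C12 hydroxyl.

Step 17
Reactants: 26 allylic alcohol ether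
Product: 29 monomer: isocitrate 1'-methyl 2'-allyl 3'-tert-butyl triester 1'-O-[15-(tert-butyldiphenylsilyloxy)drim-8(12)-en-11-yl] ether, via allylic sulfonylhydrazine 27 (not isolated), via allylic diazene 28 (not isolated)
Conditions: 2-O2NC6H4SO2NHNH2, PPh3, DEAD, N-methylmorpholine, −30 °C → rt
Reagents that add atoms: none
Why: Reductive allylic transposition: Mitsunobu N-alkylation of the sulfonylhydrazide, loss of arenesulfinic acid and retro-ene loss of N2 from the monoalkyl diazene move the double bond to C8=C12 and deliver hydrogen to C9 from the α face, anti to the C10 methyl, which should set the 9β side chain.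

Step 18
Reactants: 29 monomer
Product: 30 monomer acid (free C2' carboxylic acid; 15-silyl ether)
Conditions: Pd(PPh3)4 (5 mol %), morpholine, THF, rt
Reagents that add atoms: none
Why: Allyl ester cleavage through a π-allylpalladium complex with amine capture (Tsuji–Trost type) spares the alkene, the silyl ether and the tert-butyl and methyl esters.

Step 19
Reactants: 29 monomer
Product: 32 C3' carboxylic acid of the monomer, via trimethylsilyl ester 31 (not isolated)
Conditions: Me3SiOTf, 2,6-lutidine, CH2Cl2, 0 °C; then aq. citric acid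
Reagents that add atoms: none
Why: Silyl triflate cleavage of the tert-butyl ester (loss of isobutene from the O-silylated ester) under non-protic conditions should leave the exocyclic alkene, silyl ether and allyl ester intact.

Step 20
Reactants: 32 C3' acid
Product: 33 1',3'-dimethyl 2'-allyl triester (15-silyl ether)
Conditions: Me3SiCHN2, MeOH–toluene, 0 °C
Reagents that add atoms: (trimethylsilyl)diazomethane (C[Si](C)(C)C=[N+]=[N-])
Why: Methyl ester formation with trimethylsilyldiazomethane installs the C3' methyl ester of isocitrate unit 1 under neutral conditions.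

Step 21
Reactants: 33 silyl ether
Product: 34 monomer alcohol (free C15–OH; unit A)
Conditions: HF·pyridine, pyridine, THF, 0 °C → rt
Reagents that add atoms: none
Why: Fluoride desilylation frees the C15 hydroxyl without touching esters or the alkene.

Step 22
Reactants: 30 monomer acid; 34 monomer alcohol
Product: 35 silylated dimer (units A and B joined through isocitrate unit 2)
Conditions: 2-methyl-6-nitrobenzoic anhydride, DMAP, Et3N, CH2Cl2, rt
Reagents that add atoms: none
Why: Shiina esterification (mixed anhydride, DMAP acyl transfer) joins the hindered C2' acid to the neopentyl-type C15 alcohol; no stereocentre is formed and the mild conditions should leave C2' unepimerised.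

Step 23
Reactants: 35 silylated dimer
Product: 36 dimer alcohol (free C15–OH on unit B)
Conditions: HF·pyridine, pyridine, THF, 0 °C → rt
Reagents that add atoms: none
Why: Fluoride desilylation; the tert-butyl, allyl and methyl esters and the alkenes are inert.

Step 24
Reactants: 30 monomer acid; 36 dimer alcohol
Product: 37 protected trimer
Conditions: 2-methyl-6-nitrobenzoic anhydride, DMAP, Et3N, CH2Cl2, rt
Reagents that add atoms: none
Why: Second Shiina esterification, identical in kind to step 22, attaches unit C through isocitrate unit 3.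

Step 25
Reactants: 37 protected trimer
Product: 38 trimer with free C2' acid on isocitrate unit 1
Conditions: Pd(PPh3)4 (5 mol %), morpholine, THF, rt
Reagents that add atoms: none
Why: π-Allylpalladium cleavage of the single allyl ester.

Step 26
Reactants: 38 trimer mono-acid
Product: 40 15-O-silyl derivative of the target, via tris(trimethylsilyl) ester 39 (not isolated)
Conditions: Me3SiOTf, 2,6-lutidine, CH2Cl2, 0 °C; then aq. citric acid
Reagents that add atoms: none
Why: Silyl triflate cleavage of both tert-butyl esters under non-protic conditions avoids acid-induced isomerisation of the three exocyclic alkenes.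

Step 27
Reactants: 40 silyl ether
Product: 41 target
Conditions: HF·pyridine, pyridine, THF, 0 °C → rt
Reagents that add atoms: none
Why: Fluoride desilylation frees the C15 hydroxyl of unit C and should give the target.

**Compound list**
1 | (R)-malic acid | OC(=O)C[C@@H](O)C(=O)O | starting material
2 | (R)-2-(trifluoroacetoxy)succinic anhydride | O=C1C[C@@H](OC(=O)C(F)(F)F)C(=O)O1 | intermediate
3 | (R)-malic acid 1-methyl ester | OC(=O)C[C@@H](O)C(=O)OC | intermediate
4 | 4-allyl 1-methyl (R)-malate | C=CCOC(=O)C[C@@H](O)C(=O)OC | intermediate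
5 | tert-butyl bromoacetate | BrCC(=O)OC(C)(C)C | starting material
6 | dilithium alkoxide enolate of 4 | [Li+].[Li+].C=CCOC([O-])=C[C@@H]([O-])C(=O)OC | intermediate
7 | 3-tert-butyl 1-methyl 2-allyl (1R,2S)-1-hydroxypropane-1,2,3-tricarboxylate (isocitrate triester, free C1' OH) | C=CCOC(=O)[C@@H](CC(=O)OC(C)(C)C)[C@@H](O)C(=O)OC | intermediate
8 | 2-methylcyclohex-2-en-1-one | CC1=CCCCC1=O | starting material
9 | vinylmagnesium bromide | C=C[Mg]Br | starting material
10 | bromomagnesium enolate of (S)-2-methyl-3-vinylcyclohexanone | C=C[C@@H]1CCCC(O[Mg]Br)=C1C | intermediate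
11 | (S)-trimethyl[(2-methyl-3-vinylcyclohex-1-en-1-yl)oxy]silane | C=C[C@@H]1CCCC(O[Si](C)(C)C)=C1C | intermediate
12 | 5-bromo-2-methylpent-1-ene | C=C(C)CCCBr | starting material
13 | lithium enolate from 11 | [Li+].C=C[C@@H]1CCCC([O-])=C1C | intermediate
14 | (2S,3S)-2-methyl-2-(4-methylpent-4-en-1-yl)-3-vinylcyclohexan-1-one | O=C1CCC[C@@H](C=C)[C@]1(C)CCCC(C)=C | intermediate
15 | (4aS,9aS)-6,9a-dimethyl-2,3,4,4a,7,8,9,9a-octahydro-1H-benzo[7]annulen-1-one (trans-fused) | O=C1CCC[C@H]2C=C(C)CCC[C@]12C | intermediate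
16 | α-epoxide of 15 (oxygen anti to the angular methyl) | O=C1CCC[C@H]2[C@@H]3O[C@]3(C)CCC[C@]12C | intermediate
17 | (1R,4aS,8aS)-1,4a-dimethyl-5-oxodecahydronaphthalene-1-carbaldehyde (4α-CHO, 4β-Me) | O=C1CCC[C@H]2[C@](C)(C=O)CCC[C@]12C | intermediate
18 | (4aS,5R,8aS)-5-(hydroxymethyl)-5,8a-dimethyloctahydronaphthalen-1(2H)-one | O=C1CCC[C@H]2[C@](C)(CO)CCC[C@]12C | intermediate
19 | tert-butyldiphenylsilyl ether of 18 | O=C1CCC[C@H]2[C@](C)(CO[Si](c3ccccc3)(c3ccccc3)C(C)(C)C)CCC[C@]12C | intermediate
20 | 15-(tert-butyldiphenylsilyloxy)-12-nordrim-9(11)-ene | C=C1CCC[C@H]2[C@](C)(CO[Si](c3ccccc3)(c3ccccc3)C(C)(C)C)CCC[C@]12C | intermediate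
21 | 15-(tert-butyldiphenylsilyloxy)-12-nordrim-9(11)-en-8-ol (C8 epimers) | C=C1C(O)CC[C@H]2[C@](C)(CO[Si](c3ccccc3)(c3ccccc3)C(C)(C)C)CCC[C@]12C | intermediate
22 | 15-(tert-butyldiphenylsilyloxy)-12-nordrim-9(11)-en-8-one | C=C1C(=O)CC[C@H]2[C@](C)(CO[Si](c3ccccc3)(c3ccccc3)C(C)(C)C)CCC[C@]12C | intermediate
23 | 8,12-epoxy-15-(tert-butyldiphenylsilyloxy)drim-9(11)-ene (C8 epimers) | C=C1C2(CO2)CC[C@H]3[C@](C)(CO[Si](c4ccccc4)(c4ccccc4)C(C)(C)C)CCC[C@]13C | intermediate
24 | 11-bromo-15-(tert-butyldiphenylsilyloxy)-12-(trimethylsilyloxy)drim-8-ene | BrCC1=C(CO[Si](C)(C)C)CC[C@H]2[C@](C)(CO[Si](c3ccccc3)(c3ccccc3)C(C)(C)C)CCC[C@]12C | intermediate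
25 | ether of 7 (C1'–O–C11) with the drim-8-ene, 12-O-trimethylsilyl, 15-O-silyl | C=CCOC(=O)[C@@H](CC(=O)OC(C)(C)C)[C@@H](OCC1=C(CO[Si](C)(C)C)CC[C@H]2[C@](C)(CO[Si](c3ccccc3)(c3ccccc3)C(C)(C)C)CCC[C@]12C)C(=O)OC | intermediate
26 | same ether with free C12–OH | C=CCOC(=O)[C@@H](CC(=O)OC(C)(C)C)[C@@H](OCC1=C(CO)CC[C@H]2[C@](C)(CO[Si](c3ccccc3)(c3ccccc3)C(C)(C)C)CCC[C@]12C)C(=O)OC | intermediate
27 | N-(C12 allyl)-N-(2-nitrophenylsulfonyl)hydrazine | C=CCOC(=O)[C@@H](CC(=O)OC(C)(C)C)[C@@H](OCC1=C(CN(N)S(=O)(=O)c3ccccc3[N+](=O)[O-])CC[C@H]2[C@](C)(CO[Si](c3ccccc3)(c3ccccc3)C(C)(C)C)CCC[C@]12C)C(=O)OC | intermediate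
28 | C12 allylic diazene | C=CCOC(=O)[C@@H](CC(=O)OC(C)(C)C)[C@@H](OCC1=C(CN=N)CC[C@H]2[C@](C)(CO[Si](c3ccccc3)(c3ccccc3)C(C)(C)C)CCC[C@]12C)C(=O)OC | intermediate
29 | monomer: 1'-methyl 2'-allyl 3'-tert-butyl isocitrate 1'-O-[15-(tert-butyldiphenylsilyloxy)drim-8(12)-en-11-yl] ether (9β side chain) | C=CCOC(=O)[C@@H](CC(=O)OC(C)(C)C)[C@@H](OC[C@H]1C(=C)CC[C@H]2[C@](C)(CO[Si](c3ccccc3)(c3ccccc3)C(C)(C)C)CCC[C@]12C)C(=O)OC | intermediate
30 | monomer acid (C2' CO2H) | OC(=O)[C@@H](CC(=O)OC(C)(C)C)[C@@H](OC[C@H]1C(=C)CC[C@H]2[C@](C)(CO[Si](c3ccccc3)(c3ccccc3)C(C)(C)C)CCC[C@]12C)C(=O)OC | intermediate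
31 | C3' trimethylsilyl ester of the monomer | C=CCOC(=O)[C@@H](CC(=O)O[Si](C)(C)C)[C@@H](OC[C@H]1C(=C)CC[C@H]2[C@](C)(CO[Si](c3ccccc3)(c3ccccc3)C(C)(C)C)CCC[C@]12C)C(=O)OC | intermediate
32 | C3' carboxylic acid of the monomer | C=CCOC(=O)[C@@H](CC(=O)O)[C@@H](OC[C@H]1C(=C)CC[C@H]2[C@](C)(CO[Si](c3ccccc3)(c3ccccc3)C(C)(C)C)CCC[C@]12C)C(=O)OC | intermediate
33 | 1',3'-dimethyl 2'-allyl triester, 15-silyl ether | C=CCOC(=O)[C@@H](CC(=O)OC)[C@@H](OC[C@H]1C(=C)CC[C@H]2[C@](C)(CO[Si](c3ccccc3)(c3ccccc3)C(C)(C)C)CCC[C@]12C)C(=O)OC | intermediate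
34 | monomer alcohol (unit A, free C15–OH) | C=CCOC(=O)[C@@H](CC(=O)OC)[C@@H](OC[C@H]1C(=C)CC[C@H]2[C@](C)(CO)CCC[C@]12C)C(=O)OC | intermediate
35 | silylated dimer | C=C1CC[C@H]2[C@](C)(COC(=O)[C@@H](CC(=O)OC(C)(C)C)[C@@H](OC[C@H]3C(=C)CC[C@H]4[C@](C)(CO[Si](c5ccccc5)(c5ccccc5)C(C)(C)C)CCC[C@]34C)C(=O)OC)CCC[C@]2(C)[C@H]1CO[C@@H](C(=O)OC)[C@H](CC(=O)OC)C(=O)OCC=C | intermediate
36 | dimer alcohol | C=C1CC[C@H]2[C@](C)(COC(=O)[C@@H](CC(=O)OC(C)(C)C)[C@@H](OC[C@H]3C(=C)CC[C@H]4[C@](C)(CO)CCC[C@]34C)C(=O)OC)CCC[C@]2(C)[C@H]1CO[C@@H](C(=O)OC)[C@H](CC(=O)OC)C(=O)OCC=C | intermediate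
37 | protected trimer (allyl ester, two tert-butyl esters, silyl ether) | C=C1CC[C@H]2[C@](C)(COC(=O)[C@@H](CC(=O)OC(C)(C)C)[C@@H](OC[C@H]3C(=C)CC[C@H]4[C@](C)(COC(=O)[C@@H](CC(=O)OC(C)(C)C)[C@@H](OC[C@H]5C(=C)CC[C@H]6[C@](C)(CO[Si](c7ccccc7)(c7ccccc7)C(C)(C)C)CCC[C@]56C)C(=O)OC)CCC[C@]34C)C(=O)OC)CCC[C@]2(C)[C@H]1CO[C@@H](C(=O)OC)[C@H](CC(=O)OC)C(=O)OCC=C | intermediate
38 | trimer with free C2' acid on isocitrate unit 1 | C=C1CC[C@H]2[C@](C)(COC(=O)[C@@H](CC(=O)OC(C)(C)C)[C@@H](OC[C@H]3C(=C)CC[C@H]4[C@](C)(COC(=O)[C@@H](CC(=O)OC(C)(C)C)[C@@H](OC[C@H]5C(=C)CC[C@H]6[C@](C)(CO[Si](c7ccccc7)(c7ccccc7)C(C)(C)C)CCC[C@]56C)C(=O)OC)CCC[C@]34C)C(=O)OC)CCC[C@]2(C)[C@H]1CO[C@@H](C(=O)OC)[C@H](CC(=O)OC)C(=O)O | intermediate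
39 | tris(trimethylsilyl) ester of 40 | C=C1CC[C@H]2[C@](C)(COC(=O)[C@@H](CC(=O)O[Si](C)(C)C)[C@@H](OC[C@H]3C(=C)CC[C@H]4[C@](C)(COC(=O)[C@@H](CC(=O)O[Si](C)(C)C)[C@@H](OC[C@H]5C(=C)CC[C@H]6[C@](C)(CO[Si](c7ccccc7)(c7ccccc7)C(C)(C)C)CCC[C@]56C)C(=O)OC)CCC[C@]34C)C(=O)OC)CCC[C@]2(C)[C@H]1CO[C@@H](C(=O)OC)[C@H](CC(=O)OC)C(=O)O[Si](C)(C)C | intermediate
40 | 15-O-(tert-butyldiphenylsilyl) derivative of the target | C=C1CC[C@H]2[C@](C)(COC(=O)[C@@H](CC(=O)O)[C@@H](OC[C@H]3C(=C)CC[C@H]4[C@](C)(COC(=O)[C@@H](CC(=O)O)[C@@H](OC[C@H]5C(=C)CC[C@H]6[C@](C)(CO[Si](c7ccccc7)(c7ccccc7)C(C)(C)C)CCC[C@]56C)C(=O)OC)CCC[C@]34C)C(=O)OC)CCC[C@]2(C)[C@H]1CO[C@@H](C(=O)OC)[C@H](CC(=O)OC)C(=O)O | intermediate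
41 | target | C=C1CC[C@H]2[C@](C)(COC(=O)[C@@H](CC(=O)O)[C@@H](OC[C@H]3C(=C)CC[C@H]4[C@](C)(COC(=O)[C@@H](CC(=O)O)[C@@H](OC[C@H]5C(=C)CC[C@H]6[C@](C)(CO)CCC[C@]56C)C(=O)OC)CCC[C@]34C)C(=O)OC)CCC[C@]2(C)[C@H]1CO[C@@H](C(=O)OC)[C@H](CC(=O)OC)C(=O)O | target

**Totals**
Total step count: 27. Longest linear sequence: 23 steps (8 → 41 through steps 4–17 and 19–27).

**Steps most likely to fail**

Step 8. A 1,2-hydride shift from C15 may compete with the ring-bond shift and give the seven-membered ketone, or a long-lived C4 cation may erode the stereospecificity. The fallback replaces the cationic epoxide rearrangement by a halohydrin semipinacol in which the hydrogen on C15 is cis to the leaving group and so cannot migrate. It sets out from alkene 15. NBS in aqueous acetone should give the bromohydrin F1 (bromine on C15 from the α face, hydroxyl on C4). K2CO3 in MeOH closes it to the β-epoxide F2. MgBr2·OEt2 in warm benzene opens F2 at the tertiary C4 with inversion to the bromomagnesium alkoxide F3 (not isolated). In F3 the C15–C5 bond lies antiperiplanar to C4–Br in the diequatorial conformer, so C5 displaces bromide. The double inversion at C4 gives the same configuration as step 8, and the route is rejoined at aldehyde 17.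

Step 16. The hindered, weakly nucleophilic hydroxy triester may alkylate slowly, so that ionisation of the allylic bromide and loss to the diene, or lactonisation of 7, take over. The fallback sets out from vinyl oxirane 23 and skips the bromide. Pd(PPh3)4 ionises the allylic C8–O bond to a π-allylpalladium alkoxide, and the zinc alkoxide of 7 (from Et2Zn, THF) attacks the primary terminus C11 (palladium-catalysed allylic etherification). Work-up gives 26 directly; no new compound is formed (F0).

Step 22 (and likewise step 24). The activated C2' acid may epimerise or lose the C1' alkoxy group by β-elimination, and the neopentyl-type C15 alcohol may acylate slowly. The fallback forms the same bond by alkylation and never activates the carboxyl group. It sets out from alcohol 34, which Tf2O and 2,6-di-tert-butylpyridine convert to the C15 triflate F4. The caesium salt of acid 30 (Cs2CO3, DMF–toluene) displaces the triflate by SN2 and the route is rejoined at dimer 35.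

**Further compounds**
F1 | step 8 | bromohydrin from 15 (15α-bromo, 4β-hydroxy) | O=C1CCC[C@H]2[C@H](Br)[C@@](C)(O)CCC[C@]12C
F2 | step 8 | β-epoxide (C4/C15 epimer of 16) | O=C1CCC[C@H]2[C@H]3O[C@@]3(C)CCC[C@]12C
F3 | step 8 | bromomagnesium alkoxide of the 4α-bromo-15β-ol | O=C1CCC[C@H]2[C@@H](O[Mg]Br)[C@](C)(Br)CCC[C@]12C
F0 | step 16 | none | none
F4 | step 22 | C15 triflate of 34 | C=CCOC(=O)[C@@H](CC(=O)OC)[C@@H](OC[C@H]1C(=C)CC[C@H]2[C@](C)(COS(=O)(=O)C(F)(F)F)CCC[C@]12C)C(=O)OC
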